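## Retrosynthetic overview
1. Last C–C bond, C2'–C3' (sp3–sp3, copper catalysis): the target comes from an (S)-2-(2-bromoethyl)chroman-6-yl acetate and a C14 Grignard reagent. The Grignard reagent already holds C4', C8' and the isopropenyl end.
2. Only ring formed, the dihydropyran ring on the existing arene: enantioselective oxa-[4+2] of a dearomatised o-quinone methide (trimethylhydroquinone + CH2O) with 4-bromo-2-methylbut-1-ene. This makes O1–C2 and C3–C4 and sets C2.
3. The C14 chain is (E)-geranylacetone read from its ketone (C12') to its terminal E-methyl group (C3'). The sequence is allylic oxidation, one iridium-catalysed hydrogenation for both methyl stereocentres, Wittig methylenation after the hydrogenation, and bromination.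
4. The chain (4 steps) and the chroman bromide (3 steps) are made in parallel and joined in the final step.

Target read from the SMILES: a 6-chromanol, C29H48O2, with C2 = R, C4' = R and C8' = S. The S descriptor arises only because the isopropenyl end outranks the chroman end. Spatially C8' matches 8'R of natural α-tocopherol.

Assumption: the absolute sense of induction of the chiral catalysts (step 2, and the ruthenium catalyst of the fallback to step 2) is assigned by analogy. Both enantiomers of each, and of the IDPi of step 7, are accessible, and the one that gives the drawn configuration is meant.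

## Route

Step 1
Reactants: 1 (E)-geranylacetone, (5E)-6,10-dimethylundeca-5,9-dien-2-one
Product: 2 (5E,9E)-11-hydroxy-6,10-dimethylundeca-5,9-dien-2-one
Conditions: SeO2 (10 mol%), salicylic acid (10 mol%), t-BuOOH (2.5 equiv), CH2Cl2, 0 °C to rt, stopped at about 60% conversion (1 recycled)
Reagents that add atoms: tert-butyl hydroperoxide, CC(C)(C)OO (terminal oxygen source); selenium dioxide, O=[Se]=O (catalytic oxygen carrier)
Why: Catalytic SeO2 allylic oxidation (ene reaction, then [2,3]-sigmatropic shift) attacks the more accessible terminal isopropylidene group and oxidises only its E-methyl group, while the methyl ketone is inert at this temperature.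

Step 2
Reactants: 2 (5E,9E)-11-hydroxy-6,10-dimethylundeca-5,9-dien-2-one
Product: 3 (6S,10R)-11-hydroxy-6,10-dimethylundecan-2-one
Conditions: [Ir(cod)(L*)]BArF (1 mol%), H2 (50 bar), CH2Cl2, rt; L* = (R)-2-phenyl-7-[bis(2-methylphenyl)phosphanyloxy]-6,7-dihydro-5H-cyclopenta[b]pyridine, BArF = B[3,5-(CF3)2C6H3]4
Reagents that add atoms: none
Why: In this Ir–N,P asymmetric hydrogenation of trisubstituted alkenes, both E-alkenes show the catalyst the same local shape in the same chain direction, so H2 goes to the same enantioface of each, C6 (S) and C10 (R) are set together under catalyst control, and the ketone is not reduced.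

Step 3
Reactants: 3 (6S,10R)-11-hydroxy-6,10-dimethylundecan-2-one
Product: 4 (2R,6S)-2,6,10-trimethylundec-10-en-1-ol
Conditions: Ph3PCH3Br (2.5 equiv), KOtBu (2.4 equiv), THF, 0 °C to rt
Reagents that add atoms: methyltriphenylphosphonium bromide, C[P+](c1ccccc1)(c1ccccc1)c1ccccc1.[Br-]
Why: Wittig methylenation installs the isopropenyl end only after the hydrogenation, the excess ylide covers the free OH, and neither stereocentre is alpha to the carbonyl, so none can epimerise.

Step 4
Reactants: 4 (2R,6S)-2,6,10-trimethylundec-10-en-1-ol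
Product: 5 (6S,10R)-11-bromo-2,6,10-trimethylundec-1-ene
Conditions: CBr4, PPh3, CH2Cl2, 0 °C
Reagents that add atoms: carbon tetrabromide, BrC(Br)(Br)Br
Why: The Appel reaction substitutes at the primary carbon only (SN2), so the neighbouring stereocentre and the 1,1-disubstituted alkene are untouched.

Step 5
Reactants: 6 2,3,5-trimethylhydroquinone
Product: 8 4-hydroxy-2,3,6-trimethylphenyl acetate, via trimethylhydroquinone diacetate 7 (not isolated)
Conditions: Ac2O (2.1 equiv), pyridine, rt; then n-BuNH2 (1.1 equiv), 0 °C
Reagents that add atoms: acetic anhydride, CC(=O)OC(C)=O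
Why: Exhaustive acetylation followed by chemoselective aminolysis cleaves the acetate with one ortho-methyl much faster than the di-ortho-methyl one, which frees the phenol next to the open ring position and caps the other oxygen so the later quinone methide cannot tautomerise to duroquinone.

Step 6
Reactants: 8 4-hydroxy-2,3,6-trimethylphenyl acetate
Product: 10 4-hydroxy-3-(hydroxymethyl)-2,5,6-trimethylphenyl acetate, via benzodioxaborinine 9 (not isolated)
Conditions: PhB(OH)2, (CH2O)n, EtCO2H (cat.), toluene, reflux (Dean–Stark); then 2,2-dimethylpropane-1,3-diol, rt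
Reagents that add atoms: paraformaldehyde (as formaldehyde), C=O; phenylboronic acid, OB(O)c1ccccc1 (its atoms stay only in 9)
Why: In this boronic-acid-templated ortho-hydroxymethylation (Nagata reaction), the aryl boronate delivers formaldehyde to the only free ortho position through a six-membered transition state, and exchange to the more stable aliphatic boronate releases the o-hydroxybenzyl alcohol without touching the acetate.

Step 7 (key step)
Reactants: 10 4-hydroxy-3-(hydroxymethyl)-2,5,6-trimethylphenyl acetate; 11 4-bromo-2-methylbut-1-ene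
Product: 13 (2S)-2-(2-bromoethyl)-2,5,7,8-tetramethylchroman-6-yl acetate, via ortho-quinone methide 12 (not isolated)
Conditions: IDPi (5 mol%, of the enantiomeric series that gives 13; BINOL-derived imidodiphosphorimidate, 3,3'-aryl = 3,5-(CF3)2C6H3, N-substituent SO2CF3), 11 (10 equiv), 5 Å MS, CHCl3/cyclohexane, −20 °C, slow addition of 10; recrystallise to upgrade ee
Reagents that add atoms: none
Why: Proposed new method: the strong confined acid ionises the electron-rich o-hydroxybenzyl alcohol 10 to the dearomatised o-quinone methide 12, held as a hydrogen-bonded ion pair in the chiral pocket; the simple 1,1-disubstituted alkene 11 attacks the methide carbon with its CH2 end in a concerted but asynchronous inverse-electron-demand oxa-Diels–Alder reaction, the ring oxygen closes on the developing tertiary cation (Markovnikov sense) with rearomatisation, and the pocket distinguishes methyl from 2-bromoethyl so that C2 is set as S; the closest known reaction types are the thermal trimethylhydroquinone/formaldehyde/alkene chroman synthesis, Brønsted-acid-catalysed asymmetric cycloadditions of o-quinone methides with styrenes and tethered simple alkenes, and the IDPi-catalysed asymmetric hydroalkoxylation of unactivated 1,1-dialkyl alkenes, which already gives methyl/alkyl tertiary ethers selectively.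

Step 8
Reactants: 5 (6S,10R)-11-bromo-2,6,10-trimethylundec-1-ene; 13 (2S)-2-(2-bromoethyl)-2,5,7,8-tetramethylchroman-6-yl acetate
Product: 16 (2R)-2,5,7,8-tetramethyl-2-[(4R,8S)-4,8,12-trimethyltridec-12-en-1-yl]chroman-6-ol, via Grignard reagent 14 (not isolated), via O-acetyl target 15 (not isolated)
Conditions: 5, Mg, THF, 40 °C; then 13, Li2CuCl4 (5 mol%), THF, −20 °C to rt; then LiAlH4, 0 °C; aq. NH4Cl, under N2
Reagents that add atoms: none
Why: Kochi-type copper-catalysed sp3–sp3 coupling of a primary Grignard reagent with a primary bromide is faster than attack on the di-ortho-methyl aryl acetate and touches no stereocentre (the C2 descriptor changes from S to R only through the priority change), and LiAlH4 added to the same flask removes the acetate.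

## Compound list
1 | (5E)-6,10-dimethylundeca-5,9-dien-2-one, (E)-geranylacetone | CC(=O)CC/C=C(\C)CCC=C(C)C | starting material
2 | (5E,9E)-11-hydroxy-6,10-dimethylundeca-5,9-dien-2-one | CC(=O)CC/C=C(\C)CC/C=C(\C)CO | intermediate
3 | (6S,10R)-11-hydroxy-6,10-dimethylundecan-2-one | CC(=O)CCC[C@@H](C)CCC[C@@H](C)CO | intermediate
4 | (2R,6S)-2,6,10-trimethylundec-10-en-1-ol | C=C(C)CCC[C@@H](C)CCC[C@@H](C)CO | intermediate
5 | (6S,10R)-11-bromo-2,6,10-trimethylundec-1-ene | C=C(C)CCC[C@@H](C)CCC[C@@H](C)CBr | intermediate
6 | 2,3,5-trimethylhydroquinone | Cc1cc(O)c(C)c(C)c1O | starting material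
7 | 2,3,5-trimethyl-1,4-phenylene diacetate | CC(=O)Oc1cc(C)c(OC(C)=O)c(C)c1C | intermediate
8 | 4-hydroxy-2,3,6-trimethylphenyl acetate | CC(=O)Oc1c(C)c(C)c(O)cc1C | intermediate
9 | 5,7,8-trimethyl-2-phenyl-4H-1,3,2-benzodioxaborinin-6-yl acetate | CC(=O)Oc1c(C)c(C)c2OB(c3ccccc3)OCc2c1C | intermediate
10 | 4-hydroxy-3-(hydroxymethyl)-2,5,6-trimethylphenyl acetate | CC(=O)Oc1c(C)c(CO)c(O)c(C)c1C | intermediate
11 | 4-bromo-2-methylbut-1-ene | C=C(C)CCBr | starting material
12 | 2,5,6-trimethyl-3-methylidene-4-oxocyclohexa-1,5-dien-1-yl acetate (o-quinone methide) | C=C1C(=O)C(C)=C(C)C(OC(C)=O)=C1C | intermediate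
13 | (2S)-2-(2-bromoethyl)-2,5,7,8-tetramethylchroman-6-yl acetate | BrCC[C@]1(C)CCc2c(C)c(OC(C)=O)c(C)c(C)c2O1 | intermediate
14 | [(2R,6S)-2,6,10-trimethylundec-10-en-1-yl]magnesium bromide | C=C(C)CCC[C@@H](C)CCC[C@@H](C)C[Mg]Br | intermediate
15 | (2R)-2,5,7,8-tetramethyl-2-[(4R,8S)-4,8,12-trimethyltridec-12-en-1-yl]chroman-6-yl acetate | C=C(C)CCC[C@@H](C)CCC[C@@H](C)CCC[C@]1(C)CCc2c(C)c(OC(C)=O)c(C)c(C)c2O1 | intermediate
16 | (2R)-2,5,7,8-tetramethyl-2-[(4R,8S)-4,8,12-trimethyltridec-12-en-1-yl]chroman-6-ol | C=C(C)CCC[C@@H](C)CCC[C@@H](C)CCC[C@]1(C)CCc2c(C)c(O)c(C)c(C)c2O1 | target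

## Step count and risks
Total steps: 8. Longest linear sequence: 5 (steps 1, 2, 3, 4, 8). The chroman branch (steps 5, 6, 7, 8) is 4 steps long.

**Step 7** (new asymmetric cycloaddition; the risks are quinone methide dimerisation and low ee). The fallback sets out from 10 and comes back at 13. It gives up catalytic control and uses a classical resolution.
- Heating 10 with methyl 3-methylbut-3-enoate (xylene, 150 °C, no catalyst) gives racemic methyl (6-acetoxy-2,5,7,8-tetramethylchroman-2-yl)acetate F1.
- KOH in aqueous methanol cleaves both esters to racemic (6-hydroxy-2,5,7,8-tetramethylchroman-2-yl)acetic acid F2.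
- Crystallisation with (S)-1-phenylethylamine gives (S)-1-phenylethylammonium (S)-(6-hydroxy-2,5,7,8-tetramethylchroman-2-yl)acetate F3.
- Acidification gives (S)-(6-hydroxy-2,5,7,8-tetramethylchroman-2-yl)acetic acid F4.
- LiAlH4 gives (S)-2-(2-hydroxyethyl)-2,5,7,8-tetramethylchroman-6-ol F5.
- CBr4/PPh3 reacts only at the primary alcohol and gives (S)-2-(2-bromoethyl)-2,5,7,8-tetramethylchroman-6-ol F6.
- Ac2O/pyridine gives 13.

**Step 2** (one catalyst must control two different alkenes). The fallback sets out from 2 and comes back at 3. It sets the two centres one after the other with two different control elements.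
- Hydroxyl-directed hydrogenation with Ru(OAc)2[(R)-BINAP] (H2 100 bar, MeOH) reduces only the allylic-alcohol alkene and gives (5E,10R)-11-hydroxy-6,10-dimethylundec-5-en-2-one F7.
- The remaining isolated alkene is then hydrogenated with the Ir–N,P complex, whose ligand enantiomer can now be chosen independently, to give 3.

**Step 8** (alkyl–alkyl coupling beside an aryl acetate, with a beta-branched Grignard reagent). The fallback sets out from 13 (with 14 from 5) and comes back at 15. It replaces the substitution by carbonyl addition and radical deoxygenation.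
- Kornblum oxidation of 13 (DMSO, NaHCO3, NaI, 100 °C) gives (S)-2,5,7,8-tetramethyl-2-(2-oxoethyl)chroman-6-yl acetate F8.
- Addition of 14 at −78 °C gives (2S)-2-[(4R,8S)-2-hydroxy-4,8,12-trimethyltridec-12-en-1-yl]-2,5,7,8-tetramethylchroman-6-yl acetate F9 (both C2' epimers).
- 1,1'-Thiocarbonyldiimidazole gives the O-(imidazol-1-ylthiocarbonyl) derivative of the C2' carbinol F10.
- Bu3SnH/AIBN (Barton–McCombie) gives 15, which LiAlH4 converts into 16 as in step 8.

## Further compounds
F1 | step 7 | methyl (6-acetoxy-2,5,7,8-tetramethylchroman-2-yl)acetate, racemic | COC(=O)CC1(C)CCc2c(C)c(OC(C)=O)c(C)c(C)c2O1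
F2 | step 7 | (6-hydroxy-2,5,7,8-tetramethylchroman-2-yl)acetic acid, racemic | OC(=O)CC1(C)CCc2c(C)c(O)c(C)c(C)c2O1
F3 | step 7 | (S)-1-phenylethylammonium (S)-(6-hydroxy-2,5,7,8-tetramethylchroman-2-yl)acetate | C[C@H]([NH3+])c1ccccc1.[O-]C(=O)C[C@]1(C)CCc2c(C)c(O)c(C)c(C)c2O1
F4 | step 7 | (S)-(6-hydroxy-2,5,7,8-tetramethylchroman-2-yl)acetic acid | OC(=O)C[C@]1(C)CCc2c(C)c(O)c(C)c(C)c2O1
F5 | step 7 | (S)-2-(2-hydroxyethyl)-2,5,7,8-tetramethylchroman-6-ol | OCC[C@]1(C)CCc2c(C)c(O)c(C)c(C)c2O1
F6 | step 7 | (S)-2-(2-bromoethyl)-2,5,7,8-tetramethylchroman-6-ol | BrCC[C@]1(C)CCc2c(C)c(O)c(C)c(C)c2O1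
F7 | step 2 | (5E,10R)-11-hydroxy-6,10-dimethylundec-5-en-2-one | CC(=O)CC/C=C(\C)CCC[C@@H](C)CO
F8 | step 8 | (S)-2,5,7,8-tetramethyl-2-(2-oxoethyl)chroman-6-yl acetate | O=CC[C@]1(C)CCc2c(C)c(OC(C)=O)c(C)c(C)c2O1
F9 | step 8 | (2S)-2-[(4R,8S)-2-hydroxy-4,8,12-trimethyltridec-12-en-1-yl]-2,5,7,8-tetramethylchroman-6-yl acetate, both C2' epimers | C=C(C)CCC[C@@H](C)CCC[C@@H](C)CC(O)C[C@]1(C)CCc2c(C)c(OC(C)=O)c(C)c(C)c2O1
F10 | step 8 | O-(imidazol-1-ylthiocarbonyl) derivative of the C2' carbinol | C=C(C)CCC[C@@H](C)CCC[C@@H](C)CC(OC(=S)n1ccnc1)C[C@]1(C)CCc2c(C)c(OC(C)=O)c(C)c(C)c2O1
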